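**Compound numbers used throughout:** 1 4‑hydroxybenzoic acid; 2 bis‑silylated acid (not isolated); 3 4‑(tert‑butyldimethylsilyloxy)benzoic acid; 4 oxetan‑3‑ol; 5 oxetan‑3‑yl 4‑(tert‑butyldimethylsilyloxy)benzoate; 6 (4‑bromobutoxy)(tert‑butyl)dimethylsilane; 7 1‑phenyl‑1H‑tetrazole‑5‑thiol; 8 tetrazolyl sulfide; 9 tetrazolyl sulfone; 10 (2E,4E)‑octa‑2,4‑dienal; 11 silyl ether of the trienol; 12 (4E,6E,8E)‑dodeca‑4,6,8‑trien‑1‑ol; 13 silyl‑protected target; 14 target.

## Analysis of the target

Target 14 is acyclic apart from one benzene ring. It is a glycerol unit with a (4E,6E,8E)‑dodeca‑4,6,8‑trienyl ether on O1, a 4‑hydroxybenzoate on O2 and a free hydroxyl on O3. The only stereocentre is glycerol C2, of (S) configuration (a 1‑O‑alkyl‑2‑O‑acyl‑sn‑glycerol). It is stereogenic solely because the two CH2O arms differ in what their oxygen carries, a C12 chain on one and hydrogen on the other. The conjugated triene is sensitive to strong acid, light, oxygen and radicals. As a dialkyl‑terminated triene it has only a small thermodynamic preference for all‑E, so its geometry must be set kinetically and never equilibrated. The secondary ester next to the free primary hydroxyl can shift from O2 to O3 under base, under acid or on silica, which would give a constitutional isomer. The electron‑rich 4‑oxybenzoyl group slows this shift but does not remove it. The free phenol is acidic and nucleophilic, so it has to be masked during any acid‑catalysed bond formation and unmasked without base. The difficulty is therefore to tell the three glycerol oxygens apart in a defined absolute sense without protecting‑group sequences that invite acyl migration. The strategy rests on one feature: C2 with its acyloxy group, flanked by C1H2–O and C3H2–O, is the ring‑opened form of an oxetan‑3‑yl ester. In that ester C1 and C3 are the two enantiotopic ring methylenes, O3 is the ring oxygen, and the O1–C1 ether bond is the bond made when an alcohol opens the ring.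

## Retrosynthetic reasoning

**14 ⇒ 13 (O–Si bond).** The phenol is taken back to its tert‑butyldimethylsilyl ether 13. In the ring‑opening step a free phenol would compete as a nucleophile and as a hydrogen‑bond donor for the catalyst. An aryl silyl ether is the one mask that falls to fluoride under buffered, non‑basic conditions, so the forward step need not expose the 2‑acyl‑3‑hydroxy array to base. The forward reaction has to cleave Ar–O–Si without moving the aroyl group from O2 to O3.

**13 ⇒ 5 + 12 (ether bond O1–C1 of the glycerol unit).** This is the strategic cut. Cutting the ester C–O bond instead would lead to a 1‑O‑alkyl‑glycerol whose O3 must be protected and whose stereocentre must be bought. Cutting the O–CH2 bond on the trienyl side leads to the same chiral‑pool problem. Cutting O1–C1 and reconnecting C1 to O3 gives the achiral oxetanyl ester 5 and the alcohol 12. One bond formation then delivers the ether, the stereocentre and the free O3 hydroxyl, with the acyl group already on O2 and no protecting group on the glycerol part. The forward reaction must make the alcohol attack one specific enantiotopic methylene (the pro‑S one). It must also outrun participation of the ester carbonyl and stop after one alkylation.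

**5 ⇒ 3 + 4, and 3 ⇒ 1 (ester C–O bond, then O–Si bonds).** The oxetanyl ester is cut at the acyl–oxygen bond into the silylated acid 3 and oxetan‑3‑ol 4, a routine carbodiimide coupling. The acid 3 comes from 1 by silylation of both acidic groups and selective release of the carboxyl. The ester is made before the glycerol pattern exists, so no regioselective acylation of a diol is ever needed.

**12 ⇒ 11 ⇒ 9 + 10 (C4=C5 of the chain, after an O–Si cut).** The triene is opened at the double bond nearest the oxygen terminus. This puts the two remaining E alkenes into the commercial dienal 10, where their geometry is already fixed. It also pairs a non‑conjugated sulfone 9 with a conjugated aldehyde, the polarity in which a modified Julia olefination is trans‑selective. A cut at C6=C7 or C8=C9 would need an allylic sulfone or an unsaturated partner that must first be made with defined geometry. The hydroxyl is carried as the silyl ether 11 so that the carbanion chemistry sees no acidic proton.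

**9 ⇒ 8 ⇒ 6 + 7 (S–O bonds, then the S–C bond).** The sulfone is taken back to the sulfide 8, and this to the thiol 7 and the primary bromide 6. The bromide already carries the protected oxygen and all four carbons C1–C4. Thiolate alkylation and sulfur oxidation are among the most dependable steps available, which keeps the risk out of this branch.

## Alternatives that were turned down

**Alternative 1: dienal from a pyrylium ring.**
- Disconnection: the chain is cut at C3–C4 (and later at C8=C9), and C4–C8 are drawn from a six‑membered oxonium ring.
- Forward key step: the Grignard reagent A1, a 3‑(glyceryloxy)propyl magnesium halide made from a chiral‑pool glycerol acetonide, adds to C2 of pyrylium tetrafluoroborate A2. The resulting 2H‑pyran opens by 6π electrocyclic ring opening, and equilibration gives the 2E,4E‑dienal A3.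
- For: the stereocentre is purchased, so the absolute configuration is not in doubt; on this point the alternative is stronger than the chosen route. The dienal geometry converges thermodynamically because it is conjugated to the aldehyde, and every step has precedent.
- Against: A3 still lacks C9–C12, so an E‑selective olefination with a non‑stabilised four‑carbon partner is needed on an advanced intermediate. The glycerol part then needs acetonide removal in the presence of the triene, primary protection, acylation at O2 and deprotection. These are the operations in which acyl migration threatens. A2 is moisture‑sensitive and has to be prepared. The longest linear sequence would be about ten steps.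
- Comparison: the chosen route gives up the guaranteed configuration. In exchange it has six linear steps, no protecting group on glycerol, and a single step that sets ether, stereocentre and acyl pattern together.

**Alternative 2: Johnson–Claisen transposition.**
- Disconnection: the C2–C3 bond of the chain, with the C4=C5 alkene arising by allylic transposition.
- Forward key step: the racemic dienyl vinyl carbinol A4, from addition of a vinyl organometallic to 10, is heated with triethyl orthoacetate A5 and a trace of acid. The ketene acetal rearranges through a chair across the terminal vinyl group to the trienoate A6, and reduction of A6 would give 12.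
- For: three steps from 10 to 12 against four in the chosen branch, so it is slightly stronger on step count. The E geometry follows from the chair, the carbinol stereocentre is destroyed so a racemate suffices, and no sulfur chemistry is needed.
- Against: A4 is doubly allylic and ionises easily under acid at about 140 °C, which opens the way to dehydration and allylic scrambling. Rearrangement across the dienyl terminus would give a branched, skipped isomer. Prolonged heating of a conjugated triene risks geometric drift. Above all, this step solves only the achiral chain; the stereocentre and the acyl pattern remain untouched and would still need a chiral‑pool sequence or the oxetane opening.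
- Comparison: it is an alternative source of 12 rather than a competitor for the key disconnection. The chosen olefination offers low temperature and non‑acidic conditions for a sensitive triene.

**Alternative 3: ketoreductase reduction of a dihydroxyacetone ether.**
- Disconnection: the C2–H bond, with the stereocentre made by reduction of the ketone A7.
- Forward key step: a ketoreductase with cofactor recycling delivers hydride to one face of A7 to give the 3‑O‑silyl‑1‑O‑trienyl‑sn‑glycerol A8. Acylation at O2 and removal of two silyl groups would follow.
- For: it mirrors ether‑lipid biosynthesis. Enzymatic ketone reduction is a well‑established reaction class that often reaches very high enantiomeric purity, and either enantiomer is reachable by enzyme choice. In precedent and predictability of the stereo‑setting step it is stronger than the chosen route.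
- Against: both ketone substituents are CH2O groups that differ only remotely (trienyl against silyl), a "bulky–bulky" ketone that many enzymes accept poorly. The lipophilic substrate is barely soluble in buffer. The α,α′‑dialkoxy ketone is prone to enolisation. Making A7 means building the glycerol skeleton at the alcohol level and oxidising it, a redox detour. The primary alkyl silyl ether of the acylated product needs more forcing fluoride conditions right next to the migration‑prone ester. About nine to ten steps would be needed in total.
- Comparison: the chosen route offers convergence, no redox detour, the acyl group in place from the start, and only an aryl silyl ether to remove at the end.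

Key step: step 7

**Assumptions.**
- The sense of induction cannot be predicted for an unprecedented substrate class. The (R)‑catalyst is written in step 7, and its antipode is used if it exposes the pro‑R methylene instead.
- The silyl‑protected C4 bromide 6 is taken as a catalogue compound.

## Route

Step 1
Reactants: 1 4‑hydroxybenzoic acid
Product: 3 4‑(tert‑butyldimethylsilyloxy)benzoic acid, via silyl 4‑silyloxybenzoate 2 (not isolated)
Conditions: TBSCl (2.4 equiv), imidazole, DMF, rt; then AcOH/THF/H2O (3:1:1), rt
Reagents that add atoms: tert‑butyldimethylsilyl chloride, CC(C)(C)[Si](C)(C)Cl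
Why: Silylation of both acidic hydroxyls followed by selective solvolysis of the silyl ester, which is far more labile to aqueous acetic acid than the aryl silyl ether.

Step 2
Reactants: 3 4‑(tert‑butyldimethylsilyloxy)benzoic acid; 4 oxetan‑3‑ol
Product: 5 oxetan‑3‑yl 4‑(tert‑butyldimethylsilyloxy)benzoate
Conditions: DCC, DMAP (cat.), CH2Cl2, 0 °C → rt
Reagents that add atoms: none
Why: Steglich esterification; the acyl group passes from the O‑acylisourea via the acylpyridinium ion to the unhindered secondary alcohol, and the oxetane and the aryl silyl ether tolerate these nearly neutral conditions.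

Step 3
Reactants: 6 (4‑bromobutoxy)(tert‑butyl)dimethylsilane; 7 1‑phenyl‑1H‑tetrazole‑5‑thiol
Product: 8 5‑({4‑[(tert‑butyldimethylsilyl)oxy]butyl}sulfanyl)‑1‑phenyl‑1H‑tetrazole
Conditions: K2CO3, DMF, rt
Reagents that add atoms: none
Why: SN2 S‑alkylation of the soft tetrazolethiolate at a primary bromide; the silyl ether is inert to carbonate in DMF.

Step 4
Reactants: 8 5‑({4‑[(tert‑butyldimethylsilyl)oxy]butyl}sulfanyl)‑1‑phenyl‑1H‑tetrazole
Product: 9 5‑({4‑[(tert‑butyldimethylsilyl)oxy]butyl}sulfonyl)‑1‑phenyl‑1H‑tetrazole
Conditions: (NH4)6Mo7O24·4H2O (10 mol%), 30% aq. H2O2, EtOH, 0 °C → rt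
Reagents that add atoms: hydrogen peroxide, OO
Why: Peroxomolybdate‑catalysed oxidation of the sulfide through the sulfoxide to the sulfone, the usual way to tetrazolyl sulfones; no alkene is present yet and the primary silyl ether is expected to survive the short, mildly acidic treatment.

Step 5
Reactants: 9 5‑({4‑[(tert‑butyldimethylsilyl)oxy]butyl}sulfonyl)‑1‑phenyl‑1H‑tetrazole; 10 (2E,4E)‑octa‑2,4‑dienal
Product: 11 tert‑butyl{[(4E,6E,8E)‑dodeca‑4,6,8‑trien‑1‑yl]oxy}dimethylsilane
Conditions: KHMDS (1.1 equiv), DME, −60 °C; then 10, −60 °C → rt; Ar, dark
Reagents that add atoms: none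
Why: Julia–Kocienski olefination: the potassium sulfonyl carbanion adds to the aldehyde, and Smiles transfer of the tetrazole to oxygen with loss of sulfur dioxide and tetrazololate forms C4=C5. With a conjugated aldehyde the intermediate can pass through an allyl‑stabilised zwitterion that eliminates from its less crowded conformer, so the E alkene is expected, and the two E bonds of 10 are not touched.

Step 6
Reactants: 11 tert‑butyl{[(4E,6E,8E)‑dodeca‑4,6,8‑trien‑1‑yl]oxy}dimethylsilane
Product: 12 (4E,6E,8E)‑dodeca‑4,6,8‑trien‑1‑ol
Conditions: TBAF, THF, 0 °C → rt; Ar, dark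
Reagents that add atoms: none
Why: Fluoride‑induced cleavage of a primary silyl ether; the triene is inert to fluoride and no stereo‑element is involved.

Step 7
Reactants: 5 oxetan‑3‑yl 4‑(tert‑butyldimethylsilyloxy)benzoate; 12 (4E,6E,8E)‑dodeca‑4,6,8‑trien‑1‑ol
Product: 13 (2S)‑1‑[(4E,6E,8E)‑dodeca‑4,6,8‑trien‑1‑yloxy]‑3‑hydroxypropan‑2‑yl 4‑[(tert‑butyldimethylsilyl)oxy]benzoate
Conditions: (R)‑3,3′‑bis(2,4,6‑triisopropylphenyl)‑BINOL N‑triflylphosphoramide (10 mol%), 12 (2 equiv), dry PhMe (0.5 M), 0 °C → rt, Ar, dark; direct cold filtration through silica
Reagents that add atoms: none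
Why: Proposed new method: the acidic N–H of the catalyst hydrogen‑bonds (partly protonates) the oxetane oxygen of 5 while its phosphoryl oxygen accepts the O–H of 12, so the alcohol is delivered in SN2 fashion to one ring methylene inside the chiral pocket, with about 25 kcal/mol of ring strain driving the substitution and the proton relayed from the entering to the leaving oxygen. The closest known reaction type is the chiral‑phosphoric‑acid‑catalysed desymmetrising opening of 3‑substituted oxetanes by thiols, chloride and tethered hydroxyl or amine groups; an intermolecular aliphatic alcohol and a 3‑acyloxy substituent have not been shown, which is why the more acidic N‑triflylphosphoramide and a high concentration are chosen. No ring is closed; the four‑membered ring is opened and one C–O bond (trienyl oxygen to glycerol C1) is formed. The new stereocentre, glycerol C2, is never a reaction site: its configuration is fixed only by which enantiotopic methylene the catalyst exposes, attack at the pro‑S CH2 giving the (S) product, and the substrate handle is the difference between H and the flat aroyloxy group on that carbon, whose carbonyl can act as a second hydrogen‑bond acceptor. Three selectivities are needed: enantiotopic‑group selectivity from the catalyst pocket; intermolecular attack over participation of the ester carbonyl, which would have to reach the backside of a ring C–O bond through a strained bicyclic transition state and would give a high‑energy dioxolanium ion, whereas the alcohol is pre‑bound and in excess; and mono‑alkylation, secured because the primary hydroxyl of 13 is deactivated by the β‑acyloxy group and 12 is present in twofold excess. The triene and the aryl silyl ether are too weakly basic to engage a catalytic amount of this acid in toluene, and a short reaction time at or below room temperature limits acid‑catalysed O2→O3 acyl transfer in 13.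

Step 8
Reactants: 13 (2S)‑1‑[(4E,6E,8E)‑dodeca‑4,6,8‑trien‑1‑yloxy]‑3‑hydroxypropan‑2‑yl 4‑[(tert‑butyldimethylsilyl)oxy]benzoate
Product: 14 (2S)‑1‑[(4E,6E,8E)‑dodeca‑4,6,8‑trien‑1‑yloxy]‑3‑hydroxypropan‑2‑yl 4‑hydroxybenzoate
Conditions: TBAF/AcOH (1:1.2), THF, −20 → 0 °C; pH 7 buffer work‑up; rapid chromatography on neutral silica
Reagents that add atoms: none
Why: Fluoride attacks silicon and expels the phenoxide, the best leaving group present, so the aryl silyl ether should fall quickly even with acetic acid in the medium. The acid protonates the phenoxide at once, so no base is left to promote O2→O3 acyl transfer, which the electron‑rich 4‑oxybenzoyl group resists in any case; C2 is not touched.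

## Compound list

1 | 4‑hydroxybenzoic acid | O=C(O)c1ccc(O)cc1 | starting material
2 | tert‑butyldimethylsilyl 4‑[(tert‑butyldimethylsilyl)oxy]benzoate | CC(C)(C)[Si](C)(C)OC(=O)c1ccc(O[Si](C)(C)C(C)(C)C)cc1 | intermediate
3 | 4‑[(tert‑butyldimethylsilyl)oxy]benzoic acid | CC(C)(C)[Si](C)(C)Oc1ccc(cc1)C(=O)O | intermediate
4 | oxetan‑3‑ol | OC1COC1 | starting material
5 | oxetan‑3‑yl 4‑[(tert‑butyldimethylsilyl)oxy]benzoate | CC(C)(C)[Si](C)(C)Oc1ccc(cc1)C(=O)OC1COC1 | intermediate
6 | (4‑bromobutoxy)(tert‑butyl)dimethylsilane | CC(C)(C)[Si](C)(C)OCCCCBr | starting material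
7 | 1‑phenyl‑1H‑tetrazole‑5‑thiol | Sc1nnnn1-c1ccccc1 | starting material
8 | 5‑({4‑[(tert‑butyldimethylsilyl)oxy]butyl}sulfanyl)‑1‑phenyl‑1H‑tetrazole | CC(C)(C)[Si](C)(C)OCCCCSc1nnnn1-c1ccccc1 | intermediate
9 | 5‑({4‑[(tert‑butyldimethylsilyl)oxy]butyl}sulfonyl)‑1‑phenyl‑1H‑tetrazole | CC(C)(C)[Si](C)(C)OCCCCS(=O)(=O)c1nnnn1-c1ccccc1 | intermediate
10 | (2E,4E)‑octa‑2,4‑dienal | CCC/C=C/C=C/C=O | starting material
11 | tert‑butyl{[(4E,6E,8E)‑dodeca‑4,6,8‑trien‑1‑yl]oxy}dimethylsilane | CCC/C=C/C=C/C=C/CCCO[Si](C)(C)C(C)(C)C | intermediate
12 | (4E,6E,8E)‑dodeca‑4,6,8‑trien‑1‑ol | CCC/C=C/C=C/C=C/CCCO | intermediate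
13 | (2S)‑1‑[(4E,6E,8E)‑dodeca‑4,6,8‑trien‑1‑yloxy]‑3‑hydroxypropan‑2‑yl 4‑[(tert‑butyldimethylsilyl)oxy]benzoate | CCC/C=C/C=C/C=C/CCCOC[C@H](CO)OC(=O)c1ccc(O[Si](C)(C)C(C)(C)C)cc1 | intermediate
14 | (2S)‑1‑[(4E,6E,8E)‑dodeca‑4,6,8‑trien‑1‑yloxy]‑3‑hydroxypropan‑2‑yl 4‑hydroxybenzoate | CCC/C=C/C=C/C=C/CCCOC[C@H](CO)OC(=O)c1ccc(O)cc1 | target

## Step count and least certain steps

Total step count: 8. Longest linear sequence: 6 steps (from 6 through steps 3, 4, 5, 6, 7 and 8).

**Step 7 (key step, proposed new method).**
- What may go wrong: turnover may be low because the 3‑acyloxy group lowers the basicity of the ring oxygen and slows substitution at the neighbouring methylene. The catalyst may discriminate the two enantiotopic methylenes poorly with an intermolecular alcohol. The ester carbonyl, made more nucleophilic by the para silyloxy donor, may open the ring to a dioxolanium ion and then to ortho esters. The aroyl group may drift from O2 to O3 under the acid once the product has formed.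
- Fallback (known chemistry): it sets out from 12 and rejoins the route at 14. Mesylation (MsCl, Et3N) should give (4E,6E,8E)‑dodeca‑4,6,8‑trien‑1‑yl methanesulfonate F1. F1 alkylates the sodium alkoxide of commercial (R)‑solketal (NaH, DMF) to the acetonide ether (4R)‑4‑{[(4E,6E,8E)‑dodeca‑4,6,8‑trien‑1‑yloxy]methyl}‑2,2‑dimethyl‑1,3‑dioxolane F2. Mild hydrolysis (aq. AcOH, 40 °C) should give the diol (2S)‑3‑[(4E,6E,8E)‑dodeca‑4,6,8‑trien‑1‑yloxy]propane‑1,2‑diol F3. Selective primary silylation (TESCl, imidazole, −40 °C) gives (2R)‑1‑[(4E,6E,8E)‑dodeca‑4,6,8‑trien‑1‑yloxy]‑3‑[(triethylsilyl)oxy]propan‑2‑ol F4. Acylation with 3 (DCC, DMAP) gives the bis‑silyl ester (2R)‑1‑[(4E,6E,8E)‑dodeca‑4,6,8‑trien‑1‑yloxy]‑3‑[(triethylsilyl)oxy]propan‑2‑yl 4‑[(tert‑butyldimethylsilyl)oxy]benzoate F5. Buffered fluoride (TBAF/AcOH, 0 °C) removes both silyl groups to give 14. The stereocentre then comes from the chiral pool, at the cost of six steps in place of two.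

**Step 5 (Julia–Kocienski olefination).**
- What may go wrong: incomplete trans selectivity at the new C4=C5 bond, because tetrazolyl sulfones are less dependable with conjugated than with saturated aldehydes. Geometric isomers of a non‑polar triene are hard to separate. Halogen‑catalysed equilibration is no remedy: the thermodynamic bias of a dialkyl‑terminated triene is small and the two existing E bonds would be scrambled as well.
- Fallback: it sets out from 6 and 10 and rejoins at 11, by a classical Julia–Lythgoe sequence. Displacement of bromide with sodium benzenesulfinate (DMF, 60 °C) gives tert‑butyldimethyl[4‑(phenylsulfonyl)butoxy]silane F6. Lithiation (n‑BuLi, THF, −78 °C), addition to 10 and trapping with acetic anhydride give (6E,8E)‑1‑[(tert‑butyldimethylsilyl)oxy]‑4‑(phenylsulfonyl)dodeca‑6,8‑dien‑5‑yl acetate F7 as a diastereomer mixture. Reductive elimination (Na/Hg, Na2HPO4, MeOH/THF, −20 °C) should give 11, with trans geometry set by the equilibrating radical/anion intermediate.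

**Step 8 (desilylation).**
- What may go wrong: O2→O3 acyl migration during fluoride treatment or on silica, or slow cleavage if the buffer is too acidic.
- Fallback: it sets out from 1 and rejoins at 14, with a reductively cleaved carbonate in place of the silyl ether. Acylation of the phenol of 1 (2,2,2‑trichloroethyl chloroformate, aq. NaOH, 0 °C) gives 4‑{[(2,2,2‑trichloroethoxy)carbonyl]oxy}benzoic acid F8. Coupling with 4 (DCC, cat. DMAP, 0 °C) gives oxetan‑3‑yl 4‑{[(2,2,2‑trichloroethoxy)carbonyl]oxy}benzoate F9. Opening with 12 under the conditions of step 7 gives (2S)‑1‑[(4E,6E,8E)‑dodeca‑4,6,8‑trien‑1‑yloxy]‑3‑hydroxypropan‑2‑yl 4‑{[(2,2,2‑trichloroethoxy)carbonyl]oxy}benzoate F10. Zinc in AcOH/THF at rt then frees the phenol without fluoride or base to give 14. The electron‑withdrawing carbonate should also lower carbonyl participation in the ring opening. This fallback still depends on the unprecedented ring opening.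

**Step 4 (sulfide oxidation).**
- What may go wrong: partial loss of the primary silyl ether in the acidic peroxomolybdate medium, or stalling at the sulfoxide.
- Fallback: it sets out from 7 and rejoins at 9, with oxidation before silylation. Mitsunobu reaction of 7 with excess butane‑1,4‑diol (PPh3, DIAD, THF) gives 4‑[(1‑phenyl‑1H‑tetrazol‑5‑yl)sulfanyl]butan‑1‑ol F11. The same molybdate/peroxide oxidation, which tolerates a free hydroxyl, gives 4‑[(1‑phenyl‑1H‑tetrazol‑5‑yl)sulfonyl]butan‑1‑ol F12. Silylation (TBSCl, imidazole, CH2Cl2) then gives 9.

## Further compounds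

F1 | step 7 | (4E,6E,8E)‑dodeca‑4,6,8‑trien‑1‑yl methanesulfonate | CCC/C=C/C=C/C=C/CCCOS(C)(=O)=O
F2 | step 7 | (4R)‑4‑{[(4E,6E,8E)‑dodeca‑4,6,8‑trien‑1‑yloxy]methyl}‑2,2‑dimethyl‑1,3‑dioxolane | CCC/C=C/C=C/C=C/CCCOC[C@@H]1COC(C)(C)O1
F3 | step 7 | (2S)‑3‑[(4E,6E,8E)‑dodeca‑4,6,8‑trien‑1‑yloxy]propane‑1,2‑diol | CCC/C=C/C=C/C=C/CCCOC[C@H](CO)O
F4 | step 7 | (2R)‑1‑[(4E,6E,8E)‑dodeca‑4,6,8‑trien‑1‑yloxy]‑3‑[(triethylsilyl)oxy]propan‑2‑ol | CCC/C=C/C=C/C=C/CCCOC[C@H](CO[Si](CC)(CC)CC)O
F5 | step 7 | (2R)‑1‑[(4E,6E,8E)‑dodeca‑4,6,8‑trien‑1‑yloxy]‑3‑[(triethylsilyl)oxy]propan‑2‑yl 4‑[(tert‑butyldimethylsilyl)oxy]benzoate | CCC/C=C/C=C/C=C/CCCOC[C@H](CO[Si](CC)(CC)CC)OC(=O)c1ccc(O[Si](C)(C)C(C)(C)C)cc1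
F6 | step 5 | tert‑butyldimethyl[4‑(phenylsulfonyl)butoxy]silane | CC(C)(C)[Si](C)(C)OCCCCS(=O)(=O)c1ccccc1
F7 | step 5 | (6E,8E)‑1‑[(tert‑butyldimethylsilyl)oxy]‑4‑(phenylsulfonyl)dodeca‑6,8‑dien‑5‑yl acetate (diastereomer mixture) | CCC/C=C/C=C/C(OC(C)=O)C(CCCO[Si](C)(C)C(C)(C)C)S(=O)(=O)c1ccccc1
F8 | step 8 | 4‑{[(2,2,2‑trichloroethoxy)carbonyl]oxy}benzoic acid | OC(=O)c1ccc(OC(=O)OCC(Cl)(Cl)Cl)cc1
F9 | step 8 | oxetan‑3‑yl 4‑{[(2,2,2‑trichloroethoxy)carbonyl]oxy}benzoate | O=C(OC1COC1)c1ccc(OC(=O)OCC(Cl)(Cl)Cl)cc1
F10 | step 8 | (2S)‑1‑[(4E,6E,8E)‑dodeca‑4,6,8‑trien‑1‑yloxy]‑3‑hydroxypropan‑2‑yl 4‑{[(2,2,2‑trichloroethoxy)carbonyl]oxy}benzoate | CCC/C=C/C=C/C=C/CCCOC[C@H](CO)OC(=O)c1ccc(OC(=O)OCC(Cl)(Cl)Cl)cc1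
F11 | step 4 | 4‑[(1‑phenyl‑1H‑tetrazol‑5‑yl)sulfanyl]butan‑1‑ol | OCCCCSc1nnnn1-c1ccccc1
F12 | step 4 | 4‑[(1‑phenyl‑1H‑tetrazol‑5‑yl)sulfonyl]butan‑1‑ol | OCCCCS(=O)(=O)c1nnnn1-c1ccccc1
A1 | alternative 1 | [3‑({[(4R)‑2,2‑dimethyl‑1,3‑dioxolan‑4‑yl]methoxy})propyl]magnesium bromide | Br[Mg]CCCOC[C@@H]1COC(C)(C)O1
A2 | alternative 1 | pyrylium tetrafluoroborate | c1cc[o+]cc1.F[B-](F)(F)F
A3 | alternative 1 | (2E,4E)‑8‑{[(4R)‑2,2‑dimethyl‑1,3‑dioxolan‑4‑yl]methoxy}octa‑2,4‑dienal | O=C/C=C/C=C/CCCOC[C@H](CO1)OC1(C)C
A4 | alternative 2 | (4E,6E)‑deca‑1,4,6‑trien‑3‑ol (racemic) | C=CC(O)/C=C/C=C/CCC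
A5 | alternative 2 | triethyl orthoacetate | CCOC(C)(OCC)OCC
A6 | alternative 2 | ethyl (4E,6E,8E)‑dodeca‑4,6,8‑trienoate | CCC/C=C/C=C/C=C/CCC(=O)OCC
A7 | alternative 3 | 1‑[(tert‑butyldimethylsilyl)oxy]‑3‑[(4E,6E,8E)‑dodeca‑4,6,8‑trien‑1‑yloxy]propan‑2‑one | CCC/C=C/C=C/C=C/CCCOCC(=O)CO[Si](C)(C)C(C)(C)C
A8 | alternative 3 | (2R)‑1‑[(tert‑butyldimethylsilyl)oxy]‑3‑[(4E,6E,8E)‑dodeca‑4,6,8‑trien‑1‑yloxy]propan‑2‑ol | CCC/C=C/C=C/C=C/CCCOC[C@H](CO[Si](C)(C)C(C)(C)C)O
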